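**Plan**

1. Retrosynthetic cuts, in order: the phenol O–benzyl bond and the C9 oxidation level (CH2OH back to a 2,2,2-trichloroethyl ester); then the C2–C3 bond of the dihydrofuran ring; then the O1–C2 ether bond (phenol plus guaiacyl benzyl chloride); then the C3a–C3 bond, traced through a Claisen rearrangement to an O-allyl group on methyl vanillate.
2. Enabling feature (benzofuran numbering: O1, C2 carrying the guaiacyl ring, C3 carrying C9, C3a, C4, C5 with the methyl ester, C6, C7 with OMe, C7a; ring A is the benzoate ring): C2 is a benzylic ether carbon made hydridic by O1 and by the para-oxygenated aryl ring, and C3 sits between ring A and the ester-level carbon C9, so C3 is a donor/acceptor carbene carbon held 1,5 to that C–H bond.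
3. Forward: ring A is bought as methyl vanillate. Allylation and Claisen rearrangement place C3 and C9 on C3a, O1 is etherified with the guaiacyl CH2 (the future C2), and the allyl group is cut down to the arylacetate, esterified and diazotised. The dihydrofuran ring, the only ring made, closes last by C2–C3 bond formation; C9 is then reduced and the phenol freed.
4. Stereochemistry: C2 is fixed when the chiral dirhodium carboxylate selects one enantiotopic C2–H; C3 is then equilibrated with DBU to trans relative to C2; no later step touches either centre.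

Key step: step 9

Assumption: the (S)-phthaloyl-tert-leucinate dirhodium catalysts are taken, by analogy with related aryl benzyl ether insertions, to favour the 2R ring, so the (R)-ligand catalyst (made from (R)-tert-leucine like its antipode) is specified for the 2S target; if a first run shows the opposite sense, the mirror-image catalyst is used with nothing else changed.

**Route**

Step 1
Reactants: 1 methyl vanillate; 2 allyl bromide
Product: 3 methyl 4-(allyloxy)-3-methoxybenzoate
Conditions: K2CO3, acetone, reflux
Reagents that add atoms: none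
Why: Williamson O-alkylation (SN2) of the only acidic site, the phenol, with a reactive allylic bromide.

Step 2
Reactants: 3 methyl 4-(allyloxy)-3-methoxybenzoate
Product: 4 methyl 3-allyl-4-hydroxy-5-methoxybenzoate
Conditions: N,N-diethylaniline, 200 °C
Reagents that add atoms: none
Why: Aromatic Claisen rearrangement ([3,3]-sigmatropic shift); only one ortho position carries hydrogen and the para position is blocked by the ester, so rearomatisation should place the allyl group next to the phenol at the future C3a.

Step 3
Reactants: 5 4-(benzyloxy)-3-methoxybenzyl alcohol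
Product: 6 4-(benzyloxy)-3-methoxybenzyl chloride
Conditions: SOCl2, CH2Cl2, 0 °C; concentrated and used crude
Reagents that add atoms: thionyl chloride, O=S(Cl)Cl
Why: Chlorodehydroxylation of a primary benzylic alcohol through its chlorosulfite; the electron-rich ring makes substitution fast at 0 °C, and the chloride is used at once to avoid self-alkylation.

Step 4
Reactants: 4 methyl 3-allyl-4-hydroxy-5-methoxybenzoate; 6 4-(benzyloxy)-3-methoxybenzyl chloride
Product: 7 methyl 3-allyl-4-{[4-(benzyloxy)-3-methoxybenzyl]oxy}-5-methoxybenzoate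
Conditions: K2CO3, n-Bu4NI (cat.), DMF, 50 °C
Reagents that add atoms: none
Why: Williamson etherification (SN2) of the acidic, para-ester-activated phenoxide with a benzylic chloride, assisted by in situ halide exchange; this forms the O1–C2 bond.

Step 5
Reactants: 7 methyl 3-allyl-4-{[4-(benzyloxy)-3-methoxybenzyl]oxy}-5-methoxybenzoate
Product: 8 methyl 4-{[4-(benzyloxy)-3-methoxybenzyl]oxy}-3-methoxy-5-(2-oxoethyl)benzoate
Conditions: OsO4 (cat.), NaIO4, 2,6-lutidine, dioxane–H2O 3:1, rt
Reagents that add atoms: OsO4, O=[Os](=O)(=O)=O; sodium periodate, [Na+].[O-]I(=O)(=O)=O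
Why: Lemieux–Johnson oxidation (osmylation of the terminal alkene, then periodate cleavage of the diol); the arenes, benzyl ethers and ester are inert to these reagents and 2,6-lutidine limits over-oxidation.

Step 6
Reactants: 8 methyl 4-{[4-(benzyloxy)-3-methoxybenzyl]oxy}-3-methoxy-5-(2-oxoethyl)benzoate
Product: 9 2-[2-{[4-(benzyloxy)-3-methoxybenzyl]oxy}-3-methoxy-5-(methoxycarbonyl)phenyl]acetic acid
Conditions: NaClO2, NaH2PO4, 2-methyl-2-butene, t-BuOH–H2O, 0 °C to rt
Reagents that add atoms: sodium chlorite, [Na+].[O-]Cl=O
Why: Pinnick oxidation of the crude aldehyde under buffered conditions, with 2-methyl-2-butene trapping hypochlorous acid so the electron-rich rings are not chlorinated.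

Step 7
Reactants: 9 2-[2-{[4-(benzyloxy)-3-methoxybenzyl]oxy}-3-methoxy-5-(methoxycarbonyl)phenyl]acetic acid; 10 2,2,2-trichloroethanol
Product: 11 methyl 4-{[4-(benzyloxy)-3-methoxybenzyl]oxy}-3-methoxy-5-[2-oxo-2-(2,2,2-trichloroethoxy)ethyl]benzoate
Conditions: DCC, DMAP (cat.), CH2Cl2, 0 °C to rt
Reagents that add atoms: none
Why: Steglich esterification of an arylacetic acid with an unhindered primary alcohol; the trichloroethyl ester is chosen because it acidifies C3–H for the later epimerisation and can be removed by zinc beside the methyl ester.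

Step 8
Reactants: 11 methyl 4-{[4-(benzyloxy)-3-methoxybenzyl]oxy}-3-methoxy-5-[2-oxo-2-(2,2,2-trichloroethoxy)ethyl]benzoate
Product: 12 2,2,2-trichloroethyl 2-diazo-2-[2-{[4-(benzyloxy)-3-methoxybenzyl]oxy}-3-methoxy-5-(methoxycarbonyl)phenyl]acetate
Conditions: p-ABSA, DBU, MeCN, 0 °C to rt
Reagents that add atoms: 4-acetamidobenzenesulfonyl azide (p-ABSA), CC(=O)Nc1ccc(cc1)S(=O)(=O)N=[N+]=[N-]
Why: Regitz diazo transfer; DBU forms the enolate of the aryl- and trichloroethyl-ester-activated methylene, which attacks the sulfonyl azide and expels the sulfonamide.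

Step 9
Reactants: 12 2,2,2-trichloroethyl 2-diazo-2-[2-{[4-(benzyloxy)-3-methoxybenzyl]oxy}-3-methoxy-5-(methoxycarbonyl)phenyl]acetate
Product: 14 3-(2,2,2-trichloroethyl) 5-methyl (2S,3S)-2-[4-(benzyloxy)-3-methoxyphenyl]-7-methoxy-2,3-dihydro-1-benzofuran-3,5-dicarboxylate (trans), via cis-ester 13 (not isolated)
Conditions: Rh2(R-PTTL)4 [dirhodium tetrakis(N-phthaloyl-(R)-tert-leucinate)] (1 mol%), toluene, −60 °C; then DBU, −60 °C to rt
Reagents that add atoms: none
Why: Dinitrogen loss from 12 at the dirhodium core gives a donor/acceptor carbene at C3 that inserts, through a concerted three-centre transition state with hydride-like transfer, into one C2–H bond of the O1 benzyl ether, which O1 and the para-benzyloxy aryl ring both make electron-rich; the closest known reaction type is the enantioselective intramolecular C–H insertion of aryldiazoacetates into benzylic ether C–H bonds under chiral dirhodium carboxylate catalysis, which gives cis-2-aryl-2,3-dihydrobenzofuran-3-carboxylates. The dihydrofuran ring closes as a 1,5-insertion, C2–C3 forming across the five-atom array C3, C3a, C7a, O1, C2. C2 is set by catalyst control, the phthalimido-walled ligand pocket selecting one of the two enantiotopic hydrogens, and the kinetic insertion places aryl and ester cis (13). C3 is then set by thermodynamic control: DBU enolises the acidic C3–H of the trichloroethyl ester and reprotonation relieves the aryl/ester clash to leave trans-14, while C2 stays fixed because β-elimination of O1 is stereoelectronically poor (the C2–O1 bond lies near the nodal plane of the ring enolate). The step needs site selectivity for five-membered closure at the doubly activated C2–H over the methoxy groups, the remote O-benzyl group and the arenes, which the short ortho tether and the electronics of C2 secure, and it needs enantiotopic-hydrogen selection from the ligand and the trans outcome from the strain of the cis isomer.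

Step 10
Reactants: 14 3-(2,2,2-trichloroethyl) 5-methyl (2S,3S)-2-[4-(benzyloxy)-3-methoxyphenyl]-7-methoxy-2,3-dihydro-1-benzofuran-3,5-dicarboxylate
Product: 15 (2S,3S)-2-[4-(benzyloxy)-3-methoxyphenyl]-7-methoxy-5-(methoxycarbonyl)-2,3-dihydro-1-benzofuran-3-carboxylic acid
Conditions: Zn dust, AcOH–THF, rt
Reagents that add atoms: none
Why: Reductive fragmentation of the trichloroethyl ester (zinc insertion into C–Cl, then β-elimination of the carboxylate with loss of 1,1-dichloroethene); the methyl ester, the benzyl ether and both stereocentres should be untouched under these mildly acidic, non-enolising conditions.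

Step 11
Reactants: 15 (2S,3S)-2-[4-(benzyloxy)-3-methoxyphenyl]-7-methoxy-5-(methoxycarbonyl)-2,3-dihydro-1-benzofuran-3-carboxylic acid
Product: 16 methyl (2S,3R)-2-[4-(benzyloxy)-3-methoxyphenyl]-3-(hydroxymethyl)-7-methoxy-2,3-dihydro-1-benzofuran-5-carboxylate
Conditions: BH3·SMe2, THF, 0 °C to rt; then MeOH, aqueous work-up
Reagents that add atoms: none
Why: Chemoselective borane reduction of a carboxylic acid through its acyloxyborane; the aryl methyl ester reacts far more slowly with electrophilic borane, and C3 is not enolised (its descriptor changes from S to R only through the priority change at C9).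

Step 12
Reactants: 16 methyl (2S,3R)-2-[4-(benzyloxy)-3-methoxyphenyl]-3-(hydroxymethyl)-7-methoxy-2,3-dihydro-1-benzofuran-5-carboxylate
Product: 17 curlignan, methyl (2S,3R)-2-(4-hydroxy-3-methoxyphenyl)-3-(hydroxymethyl)-7-methoxy-2,3-dihydro-1-benzofuran-5-carboxylate
Conditions: H2 (1 atm), 10% Pd/C, EtOAc, rt, stopped at consumption of 16
Reagents that add atoms: none
Why: Catalytic hydrogenolysis of the aryl benzyl ether at its unhindered primary benzylic C–O bond; the hindered secondary C2–O1 bond of the ring should react much more slowly at 1 atm.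

**Compound list**

1 | methyl vanillate (methyl 4-hydroxy-3-methoxybenzoate) | COC(=O)c1ccc(O)c(OC)c1 | starting material
2 | allyl bromide | C=CCBr | starting material
3 | methyl 4-(allyloxy)-3-methoxybenzoate | COC(=O)c1ccc(OCC=C)c(OC)c1 | intermediate
4 | methyl 3-allyl-4-hydroxy-5-methoxybenzoate | COC(=O)c1cc(CC=C)c(O)c(OC)c1 | intermediate
5 | 4-(benzyloxy)-3-methoxybenzyl alcohol (catalogue compound; also one NaBH4 reduction from O-benzylvanillin) | COc1cc(CO)ccc1OCc1ccccc1 | starting material
6 | 4-(benzyloxy)-3-methoxybenzyl chloride | COc1cc(CCl)ccc1OCc1ccccc1 | intermediate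
7 | methyl 3-allyl-4-{[4-(benzyloxy)-3-methoxybenzyl]oxy}-5-methoxybenzoate | COC(=O)c1cc(CC=C)c(OCc2ccc(OCc3ccccc3)c(OC)c2)c(OC)c1 | intermediate
8 | methyl 4-{[4-(benzyloxy)-3-methoxybenzyl]oxy}-3-methoxy-5-(2-oxoethyl)benzoate | COC(=O)c1cc(CC=O)c(OCc2ccc(OCc3ccccc3)c(OC)c2)c(OC)c1 | intermediate
9 | 2-[2-{[4-(benzyloxy)-3-methoxybenzyl]oxy}-3-methoxy-5-(methoxycarbonyl)phenyl]acetic acid | COC(=O)c1cc(CC(=O)O)c(OCc2ccc(OCc3ccccc3)c(OC)c2)c(OC)c1 | intermediate
10 | 2,2,2-trichloroethanol | OCC(Cl)(Cl)Cl | starting material
11 | methyl 4-{[4-(benzyloxy)-3-methoxybenzyl]oxy}-3-methoxy-5-[2-oxo-2-(2,2,2-trichloroethoxy)ethyl]benzoate | COC(=O)c1cc(CC(=O)OCC(Cl)(Cl)Cl)c(OCc2ccc(OCc3ccccc3)c(OC)c2)c(OC)c1 | intermediate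
12 | 2,2,2-trichloroethyl 2-diazo-2-[2-{[4-(benzyloxy)-3-methoxybenzyl]oxy}-3-methoxy-5-(methoxycarbonyl)phenyl]acetate | COC(=O)c1cc(C(=[N+]=[N-])C(=O)OCC(Cl)(Cl)Cl)c(OCc2ccc(OCc3ccccc3)c(OC)c2)c(OC)c1 | intermediate
13 | cis-ester: 3-(2,2,2-trichloroethyl) 5-methyl (2S,3R)-2-[4-(benzyloxy)-3-methoxyphenyl]-7-methoxy-2,3-dihydro-1-benzofuran-3,5-dicarboxylate | COC(=O)c1cc(OC)c2c(c1)[C@@H](C(=O)OCC(Cl)(Cl)Cl)[C@@H](c1ccc(OCc3ccccc3)c(OC)c1)O2 | intermediate
14 | trans-ester: 3-(2,2,2-trichloroethyl) 5-methyl (2S,3S)-2-[4-(benzyloxy)-3-methoxyphenyl]-7-methoxy-2,3-dihydro-1-benzofuran-3,5-dicarboxylate | COC(=O)c1cc(OC)c2c(c1)[C@H](C(=O)OCC(Cl)(Cl)Cl)[C@@H](c1ccc(OCc3ccccc3)c(OC)c1)O2 | intermediate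
15 | (2S,3S)-2-[4-(benzyloxy)-3-methoxyphenyl]-7-methoxy-5-(methoxycarbonyl)-2,3-dihydro-1-benzofuran-3-carboxylic acid | COC(=O)c1cc(OC)c2c(c1)[C@H](C(=O)O)[C@@H](c1ccc(OCc3ccccc3)c(OC)c1)O2 | intermediate
16 | methyl (2S,3R)-2-[4-(benzyloxy)-3-methoxyphenyl]-3-(hydroxymethyl)-7-methoxy-2,3-dihydro-1-benzofuran-5-carboxylate | COC(=O)c1cc(OC)c2c(c1)[C@H](CO)[C@@H](c1ccc(OCc3ccccc3)c(OC)c1)O2 | intermediate
17 | curlignan, methyl (2S,3R)-2-(4-hydroxy-3-methoxyphenyl)-3-(hydroxymethyl)-7-methoxy-2,3-dihydro-1-benzofuran-5-carboxylate | COC(=O)c1cc(OC)c2c(c1)[C@H](CO)[C@@H](c1ccc(O)c(OC)c1)O2 | target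

**Step count**

Total: 12 steps. Longest linear sequence: 11 steps (steps 1, 2, 4 to 12 from methyl vanillate); step 3 is the one-step side branch.

**Steps most likely to fail**

Step 9. The catalyst may discriminate the two enantiotopic C2–H bonds insufficiently with this trichloroethyl ester and ortho-methoxy tether, or the base equilibration may erode C2. The fallback gives up catalyst control for resolution. It sets out from 12: Rh2(OAc)4 in CH2Cl2 at rt, then DBU, should give the racemic trans diester F1. Zn dust in AcOH–THF then gives the racemic trans acid F2. Fractional crystallisation with 1-phenylethylamine (the amine enantiomer being chosen so that the wanted salt is the less soluble one) should give the 1-phenylethylammonium salt of the (2S,3S) acid F3. Dilute HCl liberates the acid, and the route is rejoined at 15.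

Step 12. Over-reduction may occur, that is, hydrogenolytic opening of the benzylic C2–O1 bond of the ring alongside or after loss of the benzyl group. The fallback replaces reductive cleavage by Lewis-acid debenzylation. It sets out from 16: BCl3 with pentamethylbenzene in CH2Cl2 at −78 °C, where boron binds the guaiacyl methoxy/benzyloxy pair and the benzyl cation is trapped by the arene. O1 is the less basic ether oxygen because it is conjugated to the benzoate ring, so the ring should hold. The path runs through no new compound F0 and comes back to the route at 17.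

Step 5. The enolisable arylacetaldehyde may over-oxidise with loss of the benzylic carbon or self-condense during alkene cleavage. The fallback changes how the C3–C9 unit is attached and avoids the allyl group altogether. It sets out from 1: N-iodosuccinimide with catalytic CF3CO2H in MeCN should give methyl 4-hydroxy-3-iodo-5-methoxybenzoate F4. Alkylation with 6 (K2CO3, DMF) gives methyl 4-{[4-(benzyloxy)-3-methoxybenzyl]oxy}-3-iodo-5-methoxybenzoate F5. Separately, 10 is acylated with bromoacetyl bromide (pyridine, CH2Cl2) to 2,2,2-trichloroethyl bromoacetate F6, which N,N'-ditosylhydrazine and DBU in THF convert into 2,2,2-trichloroethyl diazoacetate F7. Cross-coupling of F5 with F7 (Pd(PPh3)4, Ag2CO3, Et3N, toluene, rt), a known arylation of diazoacetates at the diazo carbon, comes back to the route at 12.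

**Further compounds**

F1 | step 9 | racemic trans diester (racemate of 14) | COC(=O)c1cc(OC)c2c(c1)[C@H](C(=O)OCC(Cl)(Cl)Cl)[C@@H](c1ccc(OCc3ccccc3)c(OC)c1)O2.COC(=O)c1cc(OC)c2c(c1)[C@@H](C(=O)OCC(Cl)(Cl)Cl)[C@H](c1ccc(OCc3ccccc3)c(OC)c1)O2
F2 | step 9 | racemic trans acid (racemate of 15) | COC(=O)c1cc(OC)c2c(c1)[C@H](C(=O)O)[C@@H](c1ccc(OCc3ccccc3)c(OC)c1)O2.COC(=O)c1cc(OC)c2c(c1)[C@@H](C(=O)O)[C@H](c1ccc(OCc3ccccc3)c(OC)c1)O2
F3 | step 9 | 1-phenylethylammonium salt of the (2S,3S) acid (one amine enantiomer, drawn without its configuration) | COC(=O)c1cc(OC)c2c(c1)[C@H](C(=O)[O-])[C@@H](c1ccc(OCc3ccccc3)c(OC)c1)O2.CC([NH3+])c1ccccc1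
F0 | step 12 | none | none
F4 | step 5 | methyl 4-hydroxy-3-iodo-5-methoxybenzoate | COC(=O)c1cc(I)c(O)c(OC)c1
F5 | step 5 | methyl 4-{[4-(benzyloxy)-3-methoxybenzyl]oxy}-3-iodo-5-methoxybenzoate | COC(=O)c1cc(I)c(OCc2ccc(OCc3ccccc3)c(OC)c2)c(OC)c1
F6 | step 5 | 2,2,2-trichloroethyl bromoacetate | BrCC(=O)OCC(Cl)(Cl)Cl
F7 | step 5 | 2,2,2-trichloroethyl diazoacetate | [N-]=[N+]=CC(=O)OCC(Cl)(Cl)Cl
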